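**Plan**
- Cuts, in retrosynthetic order: (i) the C-8–prenyl bond (aryl Claisen from a 7-O-(1,1-dimethylallyl) ether); (ii) C-3–C-1′, C-2–O-2′ and O-1–C-2 (coumaronochromone core from an A-ring enaminone and a B-ring chromene-5,8-quinone); (iii) the aryl C-6–CH2 bond of the A-ring dihydropyran, which is traced back to a five-membered ring.
- Enabling feature: the ring O-5–C(CH3)2–CH2–CH2–C-6 is a 2,2-dimethyl-2,3-dihydrobenzofuran on the same C-5/C-6 edge with its exocyclic CH2 inserted into the C-3–aryl bond. The quaternary O–CMe2 carbon beside C-3 and the oxygen-flanked aryl carbon should allow a 1,2-aryl shift of the C-3–CH2 radical.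
- Forward order: phloroacetophenone → ortho allyl ether → Claisen/cycloetherification (dihydrofuran) → iodide → ring enlargement (dihydropyran) → enaminone; catechol → chromene (propargyl Claisen) → quinone; the union closes the furan and γ-pyranone rings; O-allylation/Claisen installs the prenyl group last.
- Stereochemistry: the target has no stereocentre. The single centre of 6–9 is racemic and is erased in step 6; the alkene geometry of 4 and 5 does not reach the target.

Key step: step 6

Remark: the target is achiral, so "single enantiomer" is met trivially and 6–9 are used as racemates; coumaronochromones are described with isoflavone numbering (ring A 5–8, ring B 1′–6′, furan oxygen between C-2 and C-2′); carbonate 20 is assumed to be commercial.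

Step 1
Reactants: 1 2′,4′,6′-trihydroxyacetophenone
Product: 2 4-acetyl-3,5-dihydroxyphenyl 4-methylbenzenesulfonate
Conditions: TsCl (1.0 equiv), K2CO3, acetone, reflux
Reagents that add atoms: 4-methylbenzenesulfonyl chloride, Cc1ccc(cc1)S(=O)(=O)Cl
Why: Selective O-sulfonylation should occur at the unchelated, most acidic para-OH, which leaves the two hydrogen-bonded ortho-OH groups equivalent and blocks this oxygen for the furan closure and the radical step.

Step 2
Reactants: 3 prenyl acetate
Product: 4 (E)-4-hydroxy-3-methylbut-2-en-1-yl acetate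
Conditions: SeO2 (cat.), t-BuOOH (70% aq.), CH2Cl2, 25 °C
Reagents that add atoms: tert-butyl hydroperoxide, CC(C)(C)OO
Why: Catalytic SeO2 allylic oxidation (ene reaction, then [2,3]-sigmatropic shift) should hydroxylate the (E)-methyl group of the trisubstituted alkene and give the E-allylic alcohol.

Step 3
Reactants: 2 4-acetyl-3,5-dihydroxyphenyl 4-methylbenzenesulfonate; 4 (E)-4-hydroxy-3-methylbut-2-en-1-yl acetate
Product: 5 (E)-4-[2-acetyl-3-hydroxy-5-(tosyloxy)phenoxy]-3-methylbut-2-en-1-yl acetate
Conditions: PPh3, DIAD, THF, 0 → 25 °C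
Reagents that add atoms: none
Why: Mitsunobu etherification of one of the two equivalent phenols with the primary allylic alcohol should give the mono-ether by direct SN2, and the oxygen fixed here is the future pyran oxygen O-5, so no regiochemical choice is left for later.

Step 4
Reactants: 5 (E)-4-[2-acetyl-3-hydroxy-5-(tosyloxy)phenoxy]-3-methylbut-2-en-1-yl acetate
Product: 8 rac-7-acetyl-6-hydroxy-3-(hydroxymethyl)-2,2-dimethyl-2,3-dihydro-1-benzofuran-4-yl 4-methylbenzenesulfonate, via Claisen phenol 6 (not isolated), via dihydrobenzofuran acetate 7 (not isolated)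
Conditions: 1,2-dichlorobenzene, 175 °C; then MeOH, conc. HCl (cat.), 60 °C
Reagents that add atoms: none
Why: The aromatic Claisen rearrangement can only reach the free ortho carbon next to the tosylate and unmasks a phenol beside a 1,1-disubstituted alkene; Markovnikov protonation and capture of the tertiary cation by that phenol (the tosylate forbids closure on the other oxygen) close the 2,2-dimethyl-2,3-dihydrobenzofuran, acid methanolysis frees the primary alcohol, and the new C-3 centre is formed racemic and removed in step 6.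

Step 5
Reactants: 8 rac-7-acetyl-6-hydroxy-3-(hydroxymethyl)-2,2-dimethyl-2,3-dihydro-1-benzofuran-4-yl 4-methylbenzenesulfonate
Product: 9 rac-7-acetyl-6-hydroxy-3-(iodomethyl)-2,2-dimethyl-2,3-dihydro-1-benzofuran-4-yl 4-methylbenzenesulfonate
Conditions: PPh3, I2, imidazole, CH2Cl2, 0 → 25 °C
Reagents that add atoms: iodine, II
Why: Appel-type iodination converts the primary alcohol into the radical precursor by SN2 on the alkoxyphosphonium ion and should leave the chelated phenol and the sulfonate untouched.

Step 6
Reactants: 9 rac-7-acetyl-6-hydroxy-3-(iodomethyl)-2,2-dimethyl-2,3-dihydro-1-benzofuran-4-yl 4-methylbenzenesulfonate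
Product: 10 8-acetyl-7-hydroxy-2,2-dimethyl-3,4-dihydro-2H-chromen-5-yl 4-methylbenzenesulfonate
Conditions: (Me3Si)3SiH (syringe pump), 1,1′-azobis(cyclohexanecarbonitrile), PhCl, 125 °C, 2 mM
Reagents that add atoms: none
Why: Proposed new method: iodine abstraction by the silyl radical gives the primary (dihydrobenzofuran-3-yl)methyl radical, which attacks the ipso carbon C-3a (3-exo-trig) to a cyclopropane-fused cyclohexadienyl radical and reopens by cleavage of the old C-3–C-3a bond (neophyl 1,2-aryl shift), so the exocyclic CH2 is inserted between C-3 and the arene and the five-membered ring becomes the chroman-3-yl radical. β-Scission of C-2–C-3 to the tertiary α-aryloxy radical and a styrene, followed by 6-endo-trig re-closure, leads to the same six-membered ring as the chroman-4-yl radical, and either radical is then reduced by the silane. The closest known reaction types are the neophyl rearrangement that turns 5-exo aryl-radical cyclisation products into formal 6-endo products at low hydride concentration and the Dowd–Beckwith one-carbon ring expansion. The only closures are the transient cyclopropane (3-exo) or, on the fragmentation path, the pyran ring (6-endo); no new stereocentre arises and the racemic C-3 centre of 9 is erased. The step needs rearrangement to outrun hydrogen transfer to the primary radical; a slow hydrogen donor held at low concentration at 125 °C, the gem-dimethyl group, the gain from a primary to a secondary or benzylic radical with relief of five-ring strain, and the absence of a free O–H near the radical (one phenol chelated to the acetyl group, the flanking one masked as a tosylate without abstractable C–H) should secure this.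

Step 7
Reactants: 10 8-acetyl-7-hydroxy-2,2-dimethyl-3,4-dihydro-2H-chromen-5-yl 4-methylbenzenesulfonate
Product: 11 1-(5,7-dihydroxy-2,2-dimethyl-3,4-dihydro-2H-chromen-8-yl)ethan-1-one
Conditions: KOH, H2O–1,4-dioxane, 80 °C; then aq. HCl
Reagents that add atoms: none
Why: Alkaline hydrolysis of the aryl sulfonate (attack at sulfur, no alkylating by-product) on this robust ketone should free the phenol that becomes 7-OH before any base-sensitive ring is present.

Step 8
Reactants: 11 1-(5,7-dihydroxy-2,2-dimethyl-3,4-dihydro-2H-chromen-8-yl)ethan-1-one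
Product: 12 (E)-1-(5,7-dihydroxy-2,2-dimethyl-3,4-dihydro-2H-chromen-8-yl)-3-(dimethylamino)prop-2-en-1-one
Conditions: t-BuOCH(NMe2)2, toluene, 60 °C
Reagents that add atoms: tert-butoxybis(dimethylamino)methane, CC(C)(C)OC(N(C)C)N(C)C
Why: Condensation of the methyl ketone with Bredereck's reagent, which cannot O-methylate the free phenol, should give the E-enaminone that is the C-3 nucleophile and carries the future C-2.

Step 9
Reactants: 13 catechol; 14 3-chloro-3-methylbut-1-yne
Product: 15 2-[(2-methylbut-3-yn-2-yl)oxy]phenol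
Conditions: K2CO3, KI, CuI (cat.), acetone, 56 °C (13 in excess)
Reagents that add atoms: none
Why: Copper-assisted O-propargylation of a phenol with the tertiary propargyl chloride should give the mono-ether when catechol is used in excess.

Step 10
Reactants: 15 2-[(2-methylbut-3-yn-2-yl)oxy]phenol
Product: 16 2,2-dimethyl-2H-chromen-8-ol
Conditions: PhNEt2, 185 °C
Reagents that add atoms: none
Why: Propargyl Claisen rearrangement to the only free ortho carbon, 1,5-H shift and oxa-6π electrocyclisation should give the 2,2-dimethyl-2H-chromene with the phenol at C-8.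

Step 11
Reactants: 16 2,2-dimethyl-2H-chromen-8-ol
Product: 17 2,2-dimethyl-2H-chromene-5,8-dione
Conditions: (KSO3)2NO, KH2PO4, H2O–acetone, 0 → 25 °C
Reagents that add atoms: Fremy's salt (dipotassium nitrosodisulfonate), [K+].[K+].[O]N(S(=O)(=O)[O-])S(=O)(=O)[O-]
Why: Teuber oxidation with Fremy's salt converts a phenol with a free para position into the p-quinone and should leave the chromene alkene alone.

Step 12
Reactants: 12 (E)-1-(5,7-dihydroxy-2,2-dimethyl-3,4-dihydro-2H-chromen-8-yl)-3-(dimethylamino)prop-2-en-1-one; 17 2,2-dimethyl-2H-chromene-5,8-dione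
Product: 19 8-deprenyl target (7,5′-dihydroxycoumaronochromone carrying the dihydropyran at O-5/C-6 and the 2H-pyran at C-3′/O-4′), via aroylbenzofuran 18 (not isolated)
Conditions: AcOH, 25 °C; then DDQ (1.0 equiv), 1,4-dioxane, 0 → 25 °C
Reagents that add atoms: none
Why: In a Nenitzescu-type benzofuran annulation the enaminone α-carbon should add to C-6 of the quinone (β to the C-8 carbonyl, the one not deactivated as a vinylogous ester by the ring oxygen) and the new hydroquinone OH closes the furan with loss of dimethylamine; DDQ then effects the cyclodehydrogenation (oxa-Michael addition of the chelated phenol to C-2 and loss of two hydrogens) known for the ring-chain isomeric 2′-hydroxyisoflavones, and the quinone oxygen at C-8 ends as the free 5′-OH.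

Step 13
Reactants: 19 8-deprenyl target; 20 tert-butyl (2-methylbut-3-en-2-yl) carbonate
Product: 21 7-O-(2-methylbut-3-en-2-yl) ether of 19
Conditions: Pd(PPh3)4 (cat.), THF, 0 °C
Reagents that add atoms: none
Why: Palladium-catalysed decarboxylative allylic etherification (Tsuji–Trost) should alkylate the more acidic 7-OH (a vinylogous acid) in preference to 5′-OH and, under kinetic control, at the tertiary terminus of the π-allyl complex.

Step 14
Reactants: 21 7-O-(2-methylbut-3-en-2-yl) ether of 19
Product: 22 CNP0081330.0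
Conditions: toluene, 120 °C (sealed tube)
Reagents that add atoms: none
Why: The aromatic Claisen rearrangement of the 1,1-dimethylallyl ether can only end at C-8 because C-6 is blocked by the pyran ring, so it should deliver the 3-methylbut-2-enyl group and the free 7-OH in one operation.

**Compound list**
1 | 2′,4′,6′-trihydroxyacetophenone | CC(=O)c1c(O)cc(O)cc1O | starting material
2 | 4-acetyl-3,5-dihydroxyphenyl 4-methylbenzenesulfonate | CC(=O)c1c(O)cc(OS(=O)(=O)c2ccc(C)cc2)cc1O | intermediate
3 | prenyl acetate (3-methylbut-2-en-1-yl acetate) | CC(=O)OCC=C(C)C | starting material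
4 | (E)-4-hydroxy-3-methylbut-2-en-1-yl acetate | CC(=O)OC/C=C(\C)CO | intermediate
5 | (E)-4-[2-acetyl-3-hydroxy-5-(tosyloxy)phenoxy]-3-methylbut-2-en-1-yl acetate | CC(=O)OC/C=C(\C)COc1cc(OS(=O)(=O)c2ccc(C)cc2)cc(O)c1C(C)=O | intermediate
6 | rac-2-[3-acetyl-2,4-dihydroxy-6-(tosyloxy)phenyl]-3-methylbut-3-en-1-yl acetate (Claisen phenol) | CC(=O)OCC(C(C)=C)c1c(O)c(C(C)=O)c(O)cc1OS(=O)(=O)c1ccc(C)cc1 | intermediate
7 | rac-[7-acetyl-6-hydroxy-2,2-dimethyl-4-(tosyloxy)-2,3-dihydro-1-benzofuran-3-yl]methyl acetate | CC(=O)OCC1c2c(OS(=O)(=O)c3ccc(C)cc3)cc(O)c(C(C)=O)c2OC1(C)C | intermediate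
8 | rac-7-acetyl-6-hydroxy-3-(hydroxymethyl)-2,2-dimethyl-2,3-dihydro-1-benzofuran-4-yl 4-methylbenzenesulfonate | CC(=O)c1c(O)cc(OS(=O)(=O)c2ccc(C)cc2)c2c1OC(C)(C)C2CO | intermediate
9 | rac-7-acetyl-6-hydroxy-3-(iodomethyl)-2,2-dimethyl-2,3-dihydro-1-benzofuran-4-yl 4-methylbenzenesulfonate | CC(=O)c1c(O)cc(OS(=O)(=O)c2ccc(C)cc2)c2c1OC(C)(C)C2CI | intermediate
10 | 8-acetyl-7-hydroxy-2,2-dimethyl-3,4-dihydro-2H-chromen-5-yl 4-methylbenzenesulfonate | CC(=O)c1c(O)cc(OS(=O)(=O)c2ccc(C)cc2)c2c1OC(C)(C)CC2 | intermediate
11 | 1-(5,7-dihydroxy-2,2-dimethyl-3,4-dihydro-2H-chromen-8-yl)ethan-1-one | CC(=O)c1c(O)cc(O)c2c1OC(C)(C)CC2 | intermediate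
12 | (E)-1-(5,7-dihydroxy-2,2-dimethyl-3,4-dihydro-2H-chromen-8-yl)-3-(dimethylamino)prop-2-en-1-one | CN(C)/C=C/C(=O)c1c(O)cc(O)c2c1OC(C)(C)CC2 | intermediate
13 | catechol (benzene-1,2-diol) | Oc1ccccc1O | starting material
14 | 3-chloro-3-methylbut-1-yne | CC(C)(Cl)C#C | starting material
15 | 2-[(2-methylbut-3-yn-2-yl)oxy]phenol | C#CC(C)(C)Oc1ccccc1O | intermediate
16 | 2,2-dimethyl-2H-chromen-8-ol | CC1(C)C=Cc2cccc(O)c2O1 | intermediate
17 | 2,2-dimethyl-2H-chromene-5,8-dione | CC1(C)C=CC2=C(O1)C(=O)C=CC2=O | intermediate
18 | aroylbenzofuran: (5,7-dihydroxy-2,2-dimethylchroman-8-yl) ketone of a 5-hydroxybenzofuran-3-yl unit that carries a 2,2-dimethyl-2H-pyran fused at C-6 (oxygen) and C-7 (vinyl carbon) | O=C(c1coc2c1cc(O)c1OC(C)(C)C=Cc12)c1c(O)cc(O)c2CCC(C)(C)Oc12 | intermediate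
19 | 8-deprenyl target: 7,5′-dihydroxycoumaronochromone with a 2,2-dimethyl-3,4-dihydro-2H-pyran fused at O-5/C-6 and a 2,2-dimethyl-2H-pyran fused at C-3′/O-4′ | Oc1cc2oc3oc4c5C=CC(C)(C)Oc5c(O)cc4c3c(=O)c2c2OC(C)(C)CCc12 | intermediate
20 | tert-butyl (2-methylbut-3-en-2-yl) carbonate | C=CC(C)(C)OC(=O)OC(C)(C)C | starting material
21 | 7-O-(2-methylbut-3-en-2-yl) ether of 19 | C=CC(C)(C)Oc1cc2oc3oc4c5C=CC(C)(C)Oc5c(O)cc4c3c(=O)c2c2OC(C)(C)CCc12 | intermediate
22 | CNP0081330.0 (8-prenyl derivative of 19; achiral) | CC(C)=CCc1c(O)c2c(c3c(=O)c4c(oc13)oc1c3c(c(O)cc14)OC(C)(C)C=C3)OC(C)(C)CC2 | target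

**Count**
Total steps: 14. Longest linear sequence: 10 steps (1, 3, 4, 5, 6, 7, 8, 12, 13, 14).

**Steps most likely to fail**

Step 6 (Proposed new method). Hydrogen transfer to the primary radical may outrun the 1,2-aryl shift and give simple reduction, or the radical may fragment without re-closing. The fallback sets out from 8 and returns at 10. Alcohol 8 is converted with MsCl/Et3N into the primary methanesulfonate F1. Solvolysis of F1 in hexafluoroisopropanol with 2,6-lutidine enlarges the ring ionically through aryl participation (phenonium ion, Wagner–Meerwein 1,2-aryl shift), and loss of the benzylic proton gives the 2H-chromene F2. Hydrogenation of F2 (H2, Pd/C, EtOAc) gives 10; it is harmless at this stage because no other alkene is present.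

Step 12. Conjugate addition may occur at the wrong quinone carbon or from the electron-rich A-ring carbon, and the DDQ stage may over-oxidise (benzylic dehydrogenation of the dihydropyran, oxidation of the phenols). The fallback sets out from 12 and 17 and returns at 19 by the conventional isoflavone sequence. Enaminone 12 is cyclised with iodine to the 3-iodochromone F3. Quinone 17 adds HBr to give the bromohydroquinone F4, which is protected as the bis(methoxymethyl) ether F5 and borylated (B2pin2, PdCl2(dppf), KOAc) to the pinacol boronate F6. Suzuki–Miyaura coupling of F3 with F6 gives the protected isoflavone F7, and HCl/MeOH frees the 2′,5′-dihydroxyisoflavone F8. DDQ, added slowly, then closes the furan ring by the known cyclodehydrogenation to give 19.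

Step 13. Etherification may occur at the second phenol or at the primary terminus of the π-allyl complex (linear ether), and the tertiary allyl ether may ionise again on palladium. The fallback sets out from 19 and returns at 21. Compound 19 is O-alkylated at 7-OH with 3-chloro-3-methylbut-1-yne 14 (K2CO3, KI, CuI, acetone) to the tertiary propargyl ether F9. Semi-hydrogenation of the alkyne of F9 (H2, Lindlar catalyst, quinoline) gives 21.

**Further compounds**
F1 | step 6 | rac-[7-acetyl-6-hydroxy-2,2-dimethyl-4-(tosyloxy)-2,3-dihydro-1-benzofuran-3-yl]methyl methanesulfonate | CC(=O)c1c(O)cc(OS(=O)(=O)c2ccc(C)cc2)c2c1OC(C)(C)C2COS(C)(=O)=O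
F2 | step 6 | 8-acetyl-7-hydroxy-2,2-dimethyl-2H-chromen-5-yl 4-methylbenzenesulfonate | CC(=O)c1c(O)cc(OS(=O)(=O)c2ccc(C)cc2)c2c1OC(C)(C)C=C2
F3 | step 12 | 7-hydroxy-3-iodochromone carrying the 2,2-dimethyl-3,4-dihydro-2H-pyran fused at O-5/C-6 | Oc1cc2occ(I)c(=O)c2c2OC(C)(C)CCc12
F4 | step 12 | 6-bromo-2,2-dimethyl-2H-chromene-5,8-diol | CC1(C)C=Cc2c(O)c(Br)cc(O)c2O1
F5 | step 12 | 6-bromo-5,8-bis(methoxymethoxy)-2,2-dimethyl-2H-chromene | COCOc1cc(Br)c(OCOC)c2C=CC(C)(C)Oc12
F6 | step 12 | 2-[5,8-bis(methoxymethoxy)-2,2-dimethyl-2H-chromen-6-yl]-4,4,5,5-tetramethyl-1,3,2-dioxaborolane | COCOc1cc(B2OC(C)(C)C(C)(C)O2)c(OCOC)c2C=CC(C)(C)Oc12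
F7 | step 12 | 7-hydroxy-3-[5,8-bis(methoxymethoxy)-2,2-dimethyl-2H-chromen-6-yl]chromone carrying the dihydropyran at O-5/C-6 | COCOc1cc(-c2coc3cc(O)c4CCC(C)(C)Oc4c3c2=O)c(OCOC)c2C=CC(C)(C)Oc12
F8 | step 12 | 7-hydroxy-3-(5,8-dihydroxy-2,2-dimethyl-2H-chromen-6-yl)chromone carrying the dihydropyran at O-5/C-6 (2′,5′-dihydroxyisoflavone) | Oc1cc(-c2coc3cc(O)c4CCC(C)(C)Oc4c3c2=O)c(O)c2C=CC(C)(C)Oc12
F9 | step 13 | 7-O-(2-methylbut-3-yn-2-yl) ether of 19 | C#CC(C)(C)Oc1cc2oc3oc4c5C=CC(C)(C)Oc5c(O)cc4c3c(=O)c2c2OC(C)(C)CCc12
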